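(All runs stem from a simulated flask with constants of no real substance.)

At 20 min the reading to watch is the starting material left, set against a catalyst that loses strength while the flask runs.

in all of them: free catalyst 0.26 mM

|  | starting material | partner | remark | time |
|---|---|---|---|---|
| Sunday's | 0.13 M | 0.325 M | run made earlier |  |
| Thursday's | 0.26 M | 0.325 M | run made earlier |  |
| south | 0.13 M | 0.325 M | everything together at the start | 20 min |
| west | 0.13 M | 0.325 M (fed, over 8.0 min) | all else is in the flask from the start; the feed brings no volume worth counting | 20 min |
| east | 0.13 M | 0.325 M (fed, over 50 s) | all else is in the flask from the start; the feed brings no volume worth counting | 20 min |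
| north-east | 0.13 M (fed, over 8.0 min) | 0.325 M | all else is in the flask from the start; the feed brings no volume worth counting | 20 min |

| run | time / min | product / % | starting material / % |
|---|---|---|---|
| Sunday's | 1.50 | 12.0 | 83.8 |
| Sunday's | 4.00 | 31.8 | 65.3 |
| Sunday's | 8.00 | 52.0 | 44.6 |
| Sunday's | 20.0 | 80.1 | 18.3 |
| Thursday's | 0.833 | 4.6 | 90.8 |
| Thursday's | 2.00 | 15.2 | 80.6 |
| Thursday's | 4.00 | 30.1 | 65.8 |
| Thursday's | 6.00 | 42.0 | 54.0 |

(readings scatter by 0.3 percentage points)

* which flask leads in amount of product, in percent of the starting material charged ("all alike" within 1.5 percentage points) (south / west / east / north-east / all alike)
* how much product is there at the end, in percent of the starting material charged: south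
* how much product is there at the end, in percent of the starting material charged: west
* how much product is there at the end, in percent of the starting material charged: east
* how much product is there at the end, in percent of the starting material charged: north-east



Sunday's and Thursday's runs keep nearly the same percent curve at different charges (65.3% against 65.8% at 4.00 min), so starting material falls by a pseudo-first-order constant. In Sunday's run that constant sinks from 0.0998 min⁻¹ over the early readings to 0.0742 min⁻¹ over the late ones. Read between the midpoints of those spans, this is a loss of strength of 0.0263 min⁻¹, and it puts the constant at the start at 0.107 min⁻¹. Their quotient, 4.08, is the reach, the logarithmic drop of starting material that a catalyst charge can give over its whole life. Starting material then falls by the reach times the strength at entry less the strength at the end.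

For south this leaves 18.8%, and east should differ little from south, its feed of 50 s being far shorter than the run. North-east's charge enters on average at half the feed time, which leaves 28.3%. With Sunday's unaccounted 1.6 percentage points set aside, that is 70.1% product. If the loss follows [partner], west's catalyst ages on average over 16.0 min, a shorter time than south's, and ends at 65.7% strength rather than 59.1%, so west should lead.

The forecast named west, with 80.1%, 81%, 80.3% and 70.5% for south, west, east and north-east, and held that “North-east's late-fed material gets less time and weaker catalyst”. The flasks give 80.2%, 83.6%, 80.7% and 67.6%, so west leads.

    starting material + free catalyst ⇌ free catalyst + open intermediate (K = 2.00, k = 7.81 L mol⁻¹ s⁻¹)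
    free catalyst + open intermediate ⇌ catalyst intermediate (K = 13.5 L mol⁻¹, k = 277 L mol⁻¹ s⁻¹)
    partner + catalyst intermediate → free catalyst + product (k = 82.6 L mol⁻¹ s⁻¹)
    partner + free catalyst → spent catalyst (k = 0.00214 L mol⁻¹ s⁻¹)

North-east holds 31% of its starting material against the reckoned 28.3%, and spent catalyst stands at 37.9% in west against 47.5% in south. The neighbouring flask is north-east with 0.0010 M of free catalyst. Taking the rate in proportion to catalyst multiplies the reach by 3.85, which leaves 0.782% of the starting material. That flask holds 1.06% of it, with free catalyst at 54.2% and product at 98.9%.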